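The ring carbons are numbered C1 (epoxide carbon bearing C7H2OBz), C2 (CHOH), C3 (CHOBz), C4=C5 and C6 (epoxide CH). The route rests on opening the carbocycle at its cis C4=C5 alkene: C4 and C5 become the two α-carbons of a seven-membered cyclic sulfone. A Ramberg–Bäcklund reaction then deletes the sulfur atom, contracts the thiepine to the six-membered ring and creates the C1=C6–C5=C4 diene in one operation. Its precursor, a 2,3,4,7-tetrahydrothiepine 1,1-dioxide carrying the C2/C3 trans-diol as silyl ethers, comes from a syn-aldol (C2, C3), methylenation and ring-closing metathesis (C1=C6). Hydroxyl-directed epoxidation of C1=C6 completes the target.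

Key step: step 7

Remark: TBS = tert-butyldimethylsilyl, TES = triethylsilyl, Bz = benzoyl. Compound 5 is taken as a catalogue compound. The D-configured catalyst in step 2 is chosen on the assumption that it is the mirror image of the L-catalyst giving the L-threo adduct.

Step 1
Reactants: 1 1,4-dithiane-2,5-diol (0.5 equiv, the dimer of mercaptoacetaldehyde); 2 allyl bromide
Product: 4 2-(prop-2-en-1-ylsulfanyl)acetaldehyde, via 2-sulfanylacetaldehyde 3 (not isolated)
Conditions: Et3N (1.1 equiv), CH2Cl2, 0 °C → rt; used crude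
Reagents that add atoms: none
Why: base-induced cleavage of the bis-hemithioacetal releases mercaptoacetaldehyde, whose thiolate should undergo SN2 S-allylation (thioether synthesis) faster than any aldol reaction of the aldehyde at 0 °C.

Step 2
Reactants: 4 2-(prop-2-en-1-ylsulfanyl)acetaldehyde; 5 1,3-bis(TBS-oxy)propan-2-one
Product: 6 (3S,4S)-1,3-bis(TBS-oxy)-4-hydroxy-5-(prop-2-en-1-ylsulfanyl)pentan-2-one
Conditions: O-tert-butyl-D-threonine (20 mol %), 5-methyl-1H-tetrazole (10 mol %), NMP/H2O 97:3, 4 °C; 4 and 5 equimolar, 4 added slowly by syringe pump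
Reagents that add atoms: none
Why: direct organocatalytic syn-aldol addition by primary-amine enamine catalysis, in which the (Z)-enamine of the α-silyloxy ketone (N–H···O hydrogen bond) adds to the Si face of 4 held by the carboxylic acid of the D-amino acid, so that C2 and C3 are set together as the syn (D-threo) pair and all atoms of both partners end up in the adduct.

Step 3
Reactants: 6 (3S,4S)-1,3-bis(TBS-oxy)-4-hydroxy-5-(prop-2-en-1-ylsulfanyl)pentan-2-one
Product: 7 (3S,4S)-1,3-bis(TBS-oxy)-5-(prop-2-en-1-ylsulfanyl)-4-(TES-oxy)pentan-2-one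
Conditions: TESCl, imidazole, DMAP (cat.), CH2Cl2, 0 °C
Reagents that add atoms: chlorotriethylsilane, CC[Si](Cl)(CC)CC
Why: O-silylation of the secondary alcohol under weakly basic conditions that should not cause retro-aldol cleavage or epimerisation, giving a TES ether that can later be removed together with the primary TBS ether but not with the secondary one.

Step 4
Reactants: 7 (3S,4S)-1,3-bis(TBS-oxy)-5-(prop-2-en-1-ylsulfanyl)-4-(TES-oxy)pentan-2-one
Product: 8 (3R,4S)-3-(TBS-oxy)-2-[(TBS-oxy)methyl]-5-(prop-2-en-1-ylsulfanyl)-4-(TES-oxy)pent-1-ene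
Conditions: Ph3PCH3Br (1.5 equiv), KOtBu (1.4 equiv), THF, 0 °C; then 7, 0 °C → rt
Reagents that add atoms: methyltriphenylphosphonium bromide, C[P+](c1ccccc1)(c1ccccc1)c1ccccc1.[Br-]
Why: Wittig methylenation with the unstabilised ylide, which is reactive enough for the hindered α,α'-dioxygenated ketone, while the deficit of base keeps free alkoxide away so that C2 is not epimerised and the β-silyloxy group is not eliminated.

Step 5
Reactants: 8 (3R,4S)-3-(TBS-oxy)-2-[(TBS-oxy)methyl]-5-(prop-2-en-1-ylsulfanyl)-4-(TES-oxy)pent-1-ene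
Product: 10 (3R,4S)-3-(TBS-oxy)-2-[(TBS-oxy)methyl]-5-(prop-2-en-1-ylsulfonyl)-4-(TES-oxy)pent-1-ene, via sulfoxide 9 (not isolated)
Conditions: mCPBA (2.1 equiv), NaHCO3, CH2Cl2, −20 → 0 °C
Reagents that add atoms: 3-chloroperoxybenzoic acid, O=C(OO)c1cccc(Cl)c1
Why: chemoselective oxidation of sulfide to sulfone, which should be much faster than Prilezhaev epoxidation of the monosubstituted allyl alkene or of the 1,1-disubstituted alkene deactivated by two allylic silyloxy groups.

Step 6
Reactants: 10 (3R,4S)-3-(TBS-oxy)-2-[(TBS-oxy)methyl]-5-(prop-2-en-1-ylsulfonyl)-4-(TES-oxy)pent-1-ene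
Product: 11 (3S,4R)-4-(TBS-oxy)-5-[(TBS-oxy)methyl]-3-(TES-oxy)-2,3,4,7-tetrahydrothiepine 1,1-dioxide
Conditions: Grubbs II catalyst (5–10 mol %), 1,4-benzoquinone (10 mol %), CH2Cl2 (5 mM), 40 °C
Reagents that add atoms: none
Why: ring-closing olefin metathesis, in which the ruthenium carbene loads at the unhindered allyl sulfone terminus and closes the seven-membered ring onto the 1,1-disubstituted alkene with loss of ethene, giving the endocyclic trisubstituted C1=C6 alkene that can only be Z in the ring.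

Step 7
Reactants: 11 (3S,4R)-4-(TBS-oxy)-5-[(TBS-oxy)methyl]-3-(TES-oxy)-2,3,4,7-tetrahydrothiepine 1,1-dioxide
Product: 14 (5R,6R)-6-(TBS-oxy)-1-[(TBS-oxy)methyl]-5-(TES-oxy)cyclohexa-1,3-diene, via α-bromo sulfone 12 (not isolated), via episulfone 13 (not isolated)
Conditions: CBr2F2, KOH/Al2O3, t-BuOH/CH2Cl2, 0 °C → rt
Reagents that add atoms: none
Why: Ramberg–Bäcklund reaction in its one-pot halogenative form, a reaction type known for metathesis-derived cyclic allyl sulfones: hydroxide removes the more acidic allylic α-proton at C5 (thiepine C7), the carbanion is brominated by CBr2F2 to 12, and a second deprotonation at C4 (thiepine C2) is followed by intramolecular displacement of bromide to give episulfone 13, which loses SO2 cheletropically. The C4–C5 bond that closes the six-membered carbocycle is formed in this 3-exo-tet 1,3-elimination, and extrusion of sulfur then turns the seven-membered thiepine into the cyclohexa-1,3-diene with the new C4=C5 bond conjugated to C1=C6. No stereocentre is created: the new alkene is forced to be cis by the ring, and C2 and C3 carry no acidic hydrogen and keep the configuration set in step 2. The step needs regioselective halogenation (secured by the allylic activation of C5), cyclisation of the C4 carbanion faster than E1cB loss of the C3 silyloxy group (a poor leaving group next to an intramolecular bromide), and a product without acidic C–H so that no base-induced aromatisation follows.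

Step 8
Reactants: 14 (5R,6R)-6-(TBS-oxy)-1-[(TBS-oxy)methyl]-5-(TES-oxy)cyclohexa-1,3-diene
Product: 15 (1R,6R)-6-(TBS-oxy)-5-(hydroxymethyl)cyclohexa-2,4-dien-1-ol
Conditions: HF·pyridine, excess pyridine, THF, 0 °C
Reagents that add atoms: none
Why: chemoselective buffered fluoride desilylation, in which the secondary TES ether and the primary TBS ether should be cleaved much faster than the hindered secondary TBS ether at C2, while the buffered medium avoids acid-induced aromatisation of the dihydrodiol.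

Step 9
Reactants: 15 (1R,6R)-6-(TBS-oxy)-5-(hydroxymethyl)cyclohexa-2,4-dien-1-ol
Product: 16 [(5R,6R)-5-(benzoyloxy)-6-(TBS-oxy)cyclohexa-1,3-dien-1-yl]methyl benzoate
Conditions: BzCl (2.5 equiv), pyridine, DMAP (cat.), CH2Cl2, 0 °C
Reagents that add atoms: benzoyl chloride, O=C(Cl)c1ccccc1
Why: DMAP-catalysed O-acylation (esterification) of both free hydroxyl groups while C2–O stays silylated, with retention at C3 because its C–O bond is not touched.

Step 10
Reactants: 16 [(5R,6R)-5-(benzoyloxy)-6-(TBS-oxy)cyclohexa-1,3-dien-1-yl]methyl benzoate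
Product: 17 [(5R,6R)-5-(benzoyloxy)-6-hydroxycyclohexa-1,3-dien-1-yl]methyl benzoate
Conditions: TBAF, AcOH (1:1), THF, 0 °C → rt
Reagents that add atoms: none
Why: fluoride-induced desilylation buffered with acetic acid, so that the C2 alkoxide is protonated at once and neither benzoate migration from C3–O nor elimination to the arene should occur.

Step 11
Reactants: 17 [(5R,6R)-5-(benzoyloxy)-6-hydroxycyclohexa-1,3-dien-1-yl]methyl benzoate
Product: 18 [(1S,2S,3R,6R)-3-(benzoyloxy)-2-hydroxy-7-oxabicyclo[4.1.0]hept-4-en-1-yl]methyl benzoate (target)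
Conditions: VO(acac)2 (5 mol %), t-BuOOH (1.3 equiv, anhydrous in decane), CH2Cl2, 0 °C
Reagents that add atoms: tert-butyl hydroperoxide, CC(C)(C)OO
Why: vanadium-catalysed hydroxyl-directed epoxidation of an allylic alcohol, in which the C2–O–vanadium peroxo complex delivers oxygen to the adjacent trisubstituted C1=C6 bond on the face of the C2 hydroxyl, setting C1 and C6 (epoxide cis to C2–OH, trans to C3–OBz) while the C4=C5 bond next to the benzoate is not reached.

Compound list
1 | 1,4-dithiane-2,5-diol | OC1CSC(O)CS1 | starting material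
2 | allyl bromide (3-bromoprop-1-ene) | C=CCBr | starting material
3 | 2-sulfanylacetaldehyde | O=CCS | intermediate (not isolated)
4 | 2-(prop-2-en-1-ylsulfanyl)acetaldehyde | C=CCSCC=O | intermediate
5 | 1,3-bis(tert-butyldimethylsilyloxy)propan-2-one | CC(C)(C)[Si](C)(C)OCC(=O)CO[Si](C)(C)C(C)(C)C | starting material
6 | (3S,4S)-1,3-bis(TBS-oxy)-4-hydroxy-5-(prop-2-en-1-ylsulfanyl)pentan-2-one | C=CCSC[C@@H](O)[C@H](O[Si](C)(C)C(C)(C)C)C(=O)CO[Si](C)(C)C(C)(C)C | intermediate
7 | (3S,4S)-1,3-bis(TBS-oxy)-5-(prop-2-en-1-ylsulfanyl)-4-(TES-oxy)pentan-2-one | C=CCSC[C@@H](O[Si](CC)(CC)CC)[C@H](O[Si](C)(C)C(C)(C)C)C(=O)CO[Si](C)(C)C(C)(C)C | intermediate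
8 | (3R,4S)-3-(TBS-oxy)-2-[(TBS-oxy)methyl]-5-(prop-2-en-1-ylsulfanyl)-4-(TES-oxy)pent-1-ene | C=CCSC[C@@H](O[Si](CC)(CC)CC)[C@H](O[Si](C)(C)C(C)(C)C)C(=C)CO[Si](C)(C)C(C)(C)C | intermediate
9 | sulfoxide of 8 (S-oxide, mixture at sulfur) | C=CCS(=O)C[C@@H](O[Si](CC)(CC)CC)[C@H](O[Si](C)(C)C(C)(C)C)C(=C)CO[Si](C)(C)C(C)(C)C | intermediate (not isolated)
10 | (3R,4S)-3-(TBS-oxy)-2-[(TBS-oxy)methyl]-5-(prop-2-en-1-ylsulfonyl)-4-(TES-oxy)pent-1-ene | C=CCS(=O)(=O)C[C@@H](O[Si](CC)(CC)CC)[C@H](O[Si](C)(C)C(C)(C)C)C(=C)CO[Si](C)(C)C(C)(C)C | intermediate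
11 | (3S,4R)-4-(TBS-oxy)-5-[(TBS-oxy)methyl]-3-(TES-oxy)-2,3,4,7-tetrahydrothiepine 1,1-dioxide | O=S1(=O)C[C@@H](O[Si](CC)(CC)CC)[C@H](O[Si](C)(C)C(C)(C)C)C(CO[Si](C)(C)C(C)(C)C)=CC1 | intermediate
12 | (3S,4R)-7-bromo-4-(TBS-oxy)-5-[(TBS-oxy)methyl]-3-(TES-oxy)-2,3,4,7-tetrahydrothiepine 1,1-dioxide (C7 epimers) | O=S1(=O)C[C@@H](O[Si](CC)(CC)CC)[C@H](O[Si](C)(C)C(C)(C)C)C(CO[Si](C)(C)C(C)(C)C)=CC1Br | intermediate (not isolated)
13 | (4R,5S)-4-(TBS-oxy)-3-[(TBS-oxy)methyl]-5-(TES-oxy)-7-thiabicyclo[4.1.0]hept-2-ene 7,7-dioxide (cis-fused episulfone) | O=S1(=O)C2C=C(CO[Si](C)(C)C(C)(C)C)[C@@H](O[Si](C)(C)C(C)(C)C)[C@H](O[Si](CC)(CC)CC)C12 | intermediate (not isolated)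
14 | (5R,6R)-6-(TBS-oxy)-1-[(TBS-oxy)methyl]-5-(TES-oxy)cyclohexa-1,3-diene | CC(C)(C)[Si](C)(C)OCC1=CC=C[C@@H](O[Si](CC)(CC)CC)[C@@H]1O[Si](C)(C)C(C)(C)C | intermediate
15 | (1R,6R)-6-(TBS-oxy)-5-(hydroxymethyl)cyclohexa-2,4-dien-1-ol | OCC1=CC=C[C@@H](O)[C@@H]1O[Si](C)(C)C(C)(C)C | intermediate
16 | [(5R,6R)-5-(benzoyloxy)-6-(TBS-oxy)cyclohexa-1,3-dien-1-yl]methyl benzoate | O=C(OCC1=CC=C[C@@H](OC(=O)c2ccccc2)[C@@H]1O[Si](C)(C)C(C)(C)C)c1ccccc1 | intermediate
17 | [(5R,6R)-5-(benzoyloxy)-6-hydroxycyclohexa-1,3-dien-1-yl]methyl benzoate | O=C(OCC1=CC=C[C@@H](OC(=O)c2ccccc2)[C@@H]1O)c1ccccc1 | intermediate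
18 | [(1S,2S,3R,6R)-3-(benzoyloxy)-2-hydroxy-7-oxabicyclo[4.1.0]hept-4-en-1-yl]methyl benzoate | O=C(OC[C@@]12O[C@@H]1C=C[C@@H](OC(=O)c1ccccc1)[C@@H]2O)c1ccccc1 | target

Total step count: 11. Longest linear sequence: 11 steps (1/2 → 18).

Steps most likely to fail

Step 7 (key step). Under the strongly basic one-pot conditions the carbanion at C4 may expel the C3 silyloxy group (E1cB), or the allylic α-position may be halogenated more than once, so that vinyl sulfones or halodienes form instead of the contracted diene. The fallback separates halogenation from the 1,3-elimination and sets out from 11. Kinetic deprotonation at the allylic α-carbon with LiHMDS (THF, −78 °C) and chlorination with hexachloroethane should give the isolated α-chloro sulfone (3S,4R)-7-chloro-4-(TBS-oxy)-5-[(TBS-oxy)methyl]-3-(TES-oxy)-2,3,4,7-tetrahydrothiepine 1,1-dioxide F1. Treating this with KOtBu (THF, −78 → −20 °C), with no hydroxide or excess halogen source present, should then trigger the Ramberg–Bäcklund contraction and come back to the route at 14.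

Step 2. The unbranched, easily enolised aldehyde 4 may self-condense under amine catalysis, and syn-selectivity or enantioselectivity may erode. The fallback replaces steps 2–4 by an allylboration; it sets out from 4 and 5 and comes back to the route at 8. Ketone 5 is methylenated (Ph3P=CH2, THF) to 2-methylidenepropane-1,3-diyl bis(TBS ether) F2. Allylic lithiation (s-BuLi, TMEDA, THF, −78 °C) and γ-trapping with 2-isopropoxy-4,4,5,5-tetramethyl-1,3,2-dioxaborolane, by analogy with the known preparation of γ-silyloxyallyl stannanes from allyl silyl ethers, should give the γ-silyloxyallyl boronate 2-[(2E)-3-(TBS-oxy)-2-[(TBS-oxy)methyl]prop-2-en-1-yl]-4,4,5,5-tetramethyl-1,3,2-dioxaborolane F3, with the silyloxy group cis to CH2B. Chiral phosphoric acid-catalysed allylboration of 4 (the TRIP enantiomer that directs the allyl group to the Si face of 4, expected to be (S)-TRIP; toluene, −30 °C) passes through a chair transition state and should give the syn-configured pinacol borate of the homoallylic alcohol F4. Hydrolytic work-up then gives (2S,3R)-3-(TBS-oxy)-4-[(TBS-oxy)methyl]-1-(prop-2-en-1-ylsulfanyl)pent-4-en-2-ol F5, which already carries the exocyclic methylene, and silylation with TESCl/imidazole returns to 8.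

Step 8. Discrimination among the three silyl ethers may be incomplete (loss of the C2 silyl ether or survival of the primary one), and the dihydrodiol may dehydrate to an arene under the acidic fluoride source. The fallback replaces steps 8–10 and gives up protecting-group differentiation in favour of steric differentiation. It sets out from 14: global desilylation with TBAF (THF, 0 °C) gives (1R,2R)-3-(hydroxymethyl)cyclohexa-3,5-diene-1,2-diol F6. Benzoylation with BzCl (2.05 equiv) and 2,4,6-collidine in CH2Cl2 at −78 → −40 °C should then acylate the primary allylic hydroxyl and the less hindered C3 hydroxyl before the C2 hydroxyl, which is flanked by the fully substituted C1, and comes back to the route at 17.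

Further compounds
F1 | step 7 | (3S,4R)-7-chloro-4-(TBS-oxy)-5-[(TBS-oxy)methyl]-3-(TES-oxy)-2,3,4,7-tetrahydrothiepine 1,1-dioxide | O=S1(=O)C[C@@H](O[Si](CC)(CC)CC)[C@H](O[Si](C)(C)C(C)(C)C)C(CO[Si](C)(C)C(C)(C)C)=CC1Cl
F2 | step 2 | 2-methylidenepropane-1,3-diyl bis(TBS ether) | C=C(CO[Si](C)(C)C(C)(C)C)CO[Si](C)(C)C(C)(C)C
F3 | step 2 | 2-[(2E)-3-(TBS-oxy)-2-[(TBS-oxy)methyl]prop-2-en-1-yl]-4,4,5,5-tetramethyl-1,3,2-dioxaborolane | CC1(C)OB(C/C(CO[Si](C)(C)C(C)(C)C)=C\O[Si](C)(C)C(C)(C)C)OC1(C)C
F4 | step 2 | pinacol borate of (2S,3R)-3-(TBS-oxy)-4-[(TBS-oxy)methyl]-1-(prop-2-en-1-ylsulfanyl)pent-4-en-2-ol | CC1(C)OB(O[C@H](CSCC=C)[C@H](O[Si](C)(C)C(C)(C)C)C(=C)CO[Si](C)(C)C(C)(C)C)OC1(C)C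
F5 | step 2 | (2S,3R)-3-(TBS-oxy)-4-[(TBS-oxy)methyl]-1-(prop-2-en-1-ylsulfanyl)pent-4-en-2-ol | C=CCSC[C@@H](O)[C@H](O[Si](C)(C)C(C)(C)C)C(=C)CO[Si](C)(C)C(C)(C)C
F6 | step 8 | (1R,2R)-3-(hydroxymethyl)cyclohexa-3,5-diene-1,2-diol | OCC1=CC=C[C@@H](O)[C@@H]1O
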